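**Plan**

- Cuts: first the bond from C4 of isoflavan unit 1 to ring D (the 3-aryl ring of isoflavan unit 2); then, in unit 1, O1–C8a and C2–C3 together, and C3–ring B. Unit 2 is cut the same way.
- Forward: Pd α-arylation joins ring B (or ring D) to a 2-fluoro-4-oxyacetophenone. One formylation/SNAr operation closes each chromone. The unit 1 chromone is reduced and closed to a pterocarpan, whose furan ring is not in the target. The unit 2 chromone is reduced to the (R)-isoflavan. Acid opens the pterocarpan, its C4 cation arylates ring D, and deprotection follows.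
- Enabling feature: in ring A of unit 1, C8a is ortho to C4 and meta to the C7 oxygen, and C3 lies between C4 and ring B. With C4 held as a ketone, C3–H is acidic and a fluorine on C8a is open to SNAr. The ketone is later reduced, used as leaving group and replaced by ring D.
- Stereochemistry: C3 of each unit comes from Ru transfer hydrogenation with dynamic kinetic resolution. C4 of unit 1 comes from attack on the C4 cation anti to ring B at C3, giving 3,4-trans.

Key step: step 5

Assumption: RuCl[(R,R)-TsDPEN](p-cymene) reduces both chromanones with the facial sense known for aryl alkyl ketones (the (S,S) catalyst gives (S)-1-arylalkanols), which corresponds to (4R) and, through the cis-selective dynamic kinetic resolution, to (3R). If the sense were opposite, the (S,S) catalyst would be used in steps 6 and 11.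

**Route**

Step 1
Reactants: 1 3,4-dimethoxyphenol
Product: 2 2-bromo-4,5-dimethoxyphenol
Conditions: NBS (1.0 equiv), MeCN, 0 °C
Reagents that add atoms: N-bromosuccinimide, O=C1CCC(=O)N1Br
Why: Electrophilic aromatic bromination should go to the carbon ortho to OH and para to the 3-methoxy group, the most activated and least hindered position.

Step 2
Reactants: 2 2-bromo-4,5-dimethoxyphenol
Product: 3 1-bromo-4,5-dimethoxy-2-(methoxymethoxy)benzene
Conditions: MOMCl, iPr2NEt, CH2Cl2, 0 °C to rt
Reagents that add atoms: chloromethyl methyl ether, COCCl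
Why: O-alkylation of the phenol (Williamson type) masks the future 2'-OH of ring B as a base-stable acetal that acid removes in step 6.

Step 3
Reactants: 4 1-(2-fluoro-4-hydroxyphenyl)ethan-1-one
Product: 5 1-[2-fluoro-4-(methoxymethoxy)phenyl]ethan-1-one
Conditions: MOMCl, iPr2NEt, CH2Cl2, 0 °C to rt
Reagents that add atoms: chloromethyl methyl ether, COCCl
Why: O-alkylation of the acidic para-acyl phenol gives the ring A building block with the C7 oxygen protected and the fluorine that will become the leaving group on C8a.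

Step 4
Reactants: 5 1-[2-fluoro-4-(methoxymethoxy)phenyl]ethan-1-one; 3 1-bromo-4,5-dimethoxy-2-(methoxymethoxy)benzene
Product: 6 2-[4,5-dimethoxy-2-(methoxymethoxy)phenyl]-1-[2-fluoro-4-(methoxymethoxy)phenyl]ethan-1-one
Conditions: Pd(OAc)2 (2 mol %), XPhos (4 mol %), K3PO4, toluene, 90 °C
Reagents that add atoms: none
Why: Palladium-catalysed α-arylation of the methyl ketone (Buchwald–Hartwig type) forms the C3–ring B bond; the mild phosphate base leaves the aryl fluoride alone and the ortho-substituted bromide disfavours a second arylation.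

Step 5
Reactants: 6 2-[4,5-dimethoxy-2-(methoxymethoxy)phenyl]-1-[2-fluoro-4-(methoxymethoxy)phenyl]ethan-1-one
Product: 8 3-[4,5-dimethoxy-2-(methoxymethoxy)phenyl]-7-(methoxymethoxy)-4H-chromen-4-one, via sodium hydroxymethylene-ketone enolate 7 (not isolated)
Conditions: NaH (1.1 equiv), HCO2Et (3 equiv), THF, 0 °C to rt; volatiles removed; DMSO, 120 °C
Reagents that add atoms: ethyl formate, CCOC=O
Why: NaH gives the C3 enolate of 6 (C3 lies between the C4 carbonyl and ring B), crossed Claisen condensation with ethyl formate forms C2–C3 and the ethoxide released is consumed at once in forming the stabilised enolate 7, whose oxygen on heating attacks C8a (fluorine-bearing, ortho to the C4 carbonyl) and expels fluoride from the Meisenheimer adduct to form O1–C8a. The closest known reaction types are the formate Claisen route to hydroxymethylene ketones and the intramolecular SNAr closure of 2-fluoroaroyl 1,3-dicarbonyl enolates to 4-pyranones and 4-quinolones. The pyranone ring closes by a 6-exo-trig addition–elimination at the arene carbon. No stereocentre is formed, because C3 becomes trigonal and is set only in step 6. The step needs O- and not C-arylation and intramolecular and not intermolecular fluoride displacement: attack through C3 would give a four-membered ring, one equivalent of base leaves no free alkoxide, the C7 alkoxy group is meta to C8a and does not donate to the reacting carbon, and the 2'-oxygen of ring B is masked as its MOM ether and cannot compete for C8a.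

Step 6
Reactants: 8 3-[4,5-dimethoxy-2-(methoxymethoxy)phenyl]-7-(methoxymethoxy)-4H-chromen-4-one
Product: 11 (6aR,11aR)-8,9-dimethoxy-6a,11a-dihydro-6H-[1]benzofuro[3,2-c]chromen-3-ol, via isoflavanone 9 (not isolated), via cis-isoflavan-4-ol 10 (not isolated)
Conditions: RuCl[(R,R)-TsDPEN](p-cymene) (2 mol %), HCO2H/Et3N (5:2), EtOAc, 40 °C; then conc. HCl, MeOH, 50 °C
Reagents that add atoms: none
Why: Noyori–Ikariya asymmetric transfer hydrogenation reduces the enone to the C3-labile isoflavanone 9 and then the ketone with dynamic kinetic resolution to the cis-(3R,4R)-alcohol 10 (catalyst control, C3 epimerising through the enol); acid then removes both MOM groups and the liberated 2'-OH traps the C4 cation to close the cis-fused pterocarpan ring, which carries C3 of unit 1 forward in the (R) configuration.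

Step 7
Reactants: 4 1-(2-fluoro-4-hydroxyphenyl)ethan-1-one
Product: 12 1-[4-(benzyloxy)-2-fluorophenyl]ethan-1-one
Conditions: BnBr, K2CO3, acetone, reflux
Reagents that add atoms: benzyl bromide, BrCc1ccccc1
Why: Williamson etherification gives the ring A building block of unit 2 with a benzyl group that step 12 removes together with the C4 hydroxyl.

Step 8
Reactants: 13 3-bromo-5-methoxyphenol
Product: 14 1-bromo-3-methoxy-5-(methoxymethoxy)benzene
Conditions: MOMCl, iPr2NEt, CH2Cl2, 0 °C to rt
Reagents that add atoms: chloromethyl methyl ether, COCCl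
Why: O-alkylation masks the ring D phenol with a group that survives base, fluoride, transfer hydrogenation and hydrogenolysis.

Step 9
Reactants: 12 1-[4-(benzyloxy)-2-fluorophenyl]ethan-1-one; 14 1-bromo-3-methoxy-5-(methoxymethoxy)benzene
Product: 15 1-[4-(benzyloxy)-2-fluorophenyl]-2-[3-methoxy-5-(methoxymethoxy)phenyl]ethan-1-one
Conditions: Pd(OAc)2 (2 mol %), XPhos (4 mol %), K3PO4, toluene, 90 °C, 12 in slight excess
Reagents that add atoms: none
Why: Palladium-catalysed ketone α-arylation forms the C3–ring D bond of unit 2, with the excess ketone and the higher acidity of the product holding the reaction at monoarylation.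

Step 10
Reactants: 15 1-[4-(benzyloxy)-2-fluorophenyl]-2-[3-methoxy-5-(methoxymethoxy)phenyl]ethan-1-one
Product: 17 7-(benzyloxy)-3-[3-methoxy-5-(methoxymethoxy)phenyl]-4H-chromen-4-one, via sodium hydroxymethylene-ketone enolate 16 (not isolated)
Conditions: NaH (1.1 equiv), HCO2Et (3 equiv), THF, 0 °C to rt; volatiles removed; DMSO, 120 °C
Reagents that add atoms: ethyl formate, CCOC=O
Why: The same Claisen formylation and intramolecular SNAr closure as in step 5 builds the chromone of unit 2.

Step 11
Reactants: 17 7-(benzyloxy)-3-[3-methoxy-5-(methoxymethoxy)phenyl]-4H-chromen-4-one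
Product: 19 (3R,4R)-7-(benzyloxy)-3-[3-methoxy-5-(methoxymethoxy)phenyl]chroman-4-ol, via isoflavanone 18 (not isolated)
Conditions: RuCl[(R,R)-TsDPEN](p-cymene) (2 mol %), HCO2H/Et3N (5:2), EtOAc, 40 °C
Reagents that add atoms: none
Why: Noyori–Ikariya transfer hydrogenation with dynamic kinetic resolution, as in step 6, should give the cis alcohol and so set C3 of unit 2 under catalyst control.

Step 12
Reactants: 19 (3R,4R)-7-(benzyloxy)-3-[3-methoxy-5-(methoxymethoxy)phenyl]chroman-4-ol
Product: 20 (3R)-3-[3-methoxy-5-(methoxymethoxy)phenyl]chroman-7-ol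
Conditions: H2 (1 atm), 10% Pd/C, EtOH–AcOH (20:1), rt
Reagents that add atoms: none
Why: Hydrogenolysis cleaves the benzyl ether and the para-oxygen-activated benzylic C4–O bond on the metal surface without a free cation, so C3 keeps its configuration.

Step 13
Reactants: 20 (3R)-3-[3-methoxy-5-(methoxymethoxy)phenyl]chroman-7-ol
Product: 21 (3R)-3-[3-methoxy-5-(methoxymethoxy)phenyl]chroman-7-yl pivalate
Conditions: PivCl, Et3N, DMAP (cat.), CH2Cl2, 0 °C
Reagents that add atoms: pivaloyl chloride, CC(C)(C)C(=O)Cl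
Why: Acylation of the only free phenol turns the C7 oxygen of unit 2 into an ester, which deactivates its ring A towards the electrophile of step 16.

Step 14
Reactants: 21 (3R)-3-[3-methoxy-5-(methoxymethoxy)phenyl]chroman-7-yl pivalate
Product: 22 (3R)-3-(3-hydroxy-5-methoxyphenyl)chroman-7-yl pivalate
Conditions: HCl (cat.), MeOH, 40 °C
Reagents that add atoms: none
Why: Acid-catalysed acetal methanolysis frees the ring D phenol while the hindered aryl pivalate is left intact.

Step 15
Reactants: 22 (3R)-3-(3-hydroxy-5-methoxyphenyl)chroman-7-yl pivalate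
Product: 23 (3R)-3-{3-methoxy-5-[(triisopropylsilyl)oxy]phenyl}chroman-7-yl pivalate
Conditions: TIPSCl, imidazole, DMF, rt
Reagents that add atoms: chlorotriisopropylsilane, CC(C)[Si](Cl)(C(C)C)C(C)C
Why: Silylation gives a still electron-donating but bulky ether that shields both ring D carbons ortho to it.

Step 16
Reactants: 11 (6aR,11aR)-8,9-dimethoxy-6a,11a-dihydro-6H-[1]benzofuro[3,2-c]chromen-3-ol; 23 (3R)-3-{3-methoxy-5-[(triisopropylsilyl)oxy]phenyl}chroman-7-yl pivalate
Product: 25 (3R)-3-{2-[(3R,4S)-7-hydroxy-3-(2-hydroxy-4,5-dimethoxyphenyl)chroman-4-yl]-3-methoxy-5-[(triisopropylsilyl)oxy]phenyl}chroman-7-yl pivalate, via para-quinone methide 24 (not isolated)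
Conditions: BF3·OEt2 (30 mol %), CH2Cl2–(CF3)2CHOH (4:1), −20 to 0 °C, 23 (2.5 equiv, excess recovered)
Reagents that add atoms: none
Why: In this Friedel–Crafts alkylation acid opens the benzylic C–O bond of the pterocarpan to the para-quinone methide 24 (the C7 hydroxyl is para to C4), whose protonated form should be attacked by ring D of 23 at its one activated carbon not next to the silyl ether (para to OSi, ortho to OMe; ring A of 23 is deactivated by the pivalate), from the face opposite ring B at C3, which sets C4 as (S) and the 3,4-trans relationship while C3 is untouched.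

Step 17
Reactants: 25 (3R)-3-{2-[(3R,4S)-7-hydroxy-3-(2-hydroxy-4,5-dimethoxyphenyl)chroman-4-yl]-3-methoxy-5-[(triisopropylsilyl)oxy]phenyl}chroman-7-yl pivalate
Product: 27 (3R,4S)-3-(2-hydroxy-4,5-dimethoxyphenyl)-4-{4-hydroxy-2-[(3R)-7-hydroxychroman-3-yl]-6-methoxyphenyl}chroman-7-ol, via desilylated pivalate 26 (not isolated)
Conditions: Bu4NF, THF, 0 °C; then LiOH, MeOH–H2O, rt, under argon; dilute HCl work-up
Reagents that add atoms: none
Why: Fluoride cleaves the aryl silyl ether and hydroxide saponifies the aryl pivalate, neither of which touches a stereocentre or a methyl ether.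

**Compound list**

1 | 3,4-dimethoxyphenol | COc1ccc(O)cc1OC | starting material
2 | 2-bromo-4,5-dimethoxyphenol | COc1cc(O)c(Br)cc1OC | intermediate
3 | 1-bromo-4,5-dimethoxy-2-(methoxymethoxy)benzene | COCOc1cc(OC)c(OC)cc1Br | intermediate
4 | 1-(2-fluoro-4-hydroxyphenyl)ethan-1-one | CC(=O)c1ccc(O)cc1F | starting material
5 | 1-[2-fluoro-4-(methoxymethoxy)phenyl]ethan-1-one | CC(=O)c1ccc(OCOC)cc1F | intermediate
6 | 2-[4,5-dimethoxy-2-(methoxymethoxy)phenyl]-1-[2-fluoro-4-(methoxymethoxy)phenyl]ethan-1-one | COCOc1cc(OC)c(OC)cc1CC(=O)c1ccc(OCOC)cc1F | intermediate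
7 | sodium (Z)-2-[4,5-dimethoxy-2-(methoxymethoxy)phenyl]-3-[2-fluoro-4-(methoxymethoxy)phenyl]-3-oxoprop-1-en-1-olate (not isolated) | [Na+].[O-]/C=C(/c1cc(OC)c(OC)cc1OCOC)C(=O)c1ccc(OCOC)cc1F | intermediate
8 | 3-[4,5-dimethoxy-2-(methoxymethoxy)phenyl]-7-(methoxymethoxy)-4H-chromen-4-one | COCOc1cc(OC)c(OC)cc1-c1coc2cc(OCOC)ccc2c1=O | intermediate
9 | 3-[4,5-dimethoxy-2-(methoxymethoxy)phenyl]-7-(methoxymethoxy)chroman-4-one, C3 configurationally labile (not isolated) | COCOc1cc(OC)c(OC)cc1C1COc2cc(OCOC)ccc2C1=O | intermediate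
10 | (3R,4R)-3-[4,5-dimethoxy-2-(methoxymethoxy)phenyl]-7-(methoxymethoxy)chroman-4-ol, cis (not isolated) | COCOc1cc(OC)c(OC)cc1[C@@H]1COc2cc(OCOC)ccc2[C@@H]1O | intermediate
11 | (6aR,11aR)-8,9-dimethoxy-6a,11a-dihydro-6H-[1]benzofuro[3,2-c]chromen-3-ol (3-hydroxy-8,9-dimethoxypterocarpan) | COc1cc2c(cc1OC)[C@@H]1COc3cc(O)ccc3[C@@H]1O2 | intermediate
12 | 1-[4-(benzyloxy)-2-fluorophenyl]ethan-1-one | CC(=O)c1ccc(OCc2ccccc2)cc1F | intermediate
13 | 3-bromo-5-methoxyphenol | COc1cc(O)cc(Br)c1 | starting material
14 | 1-bromo-3-methoxy-5-(methoxymethoxy)benzene | COCOc1cc(OC)cc(Br)c1 | intermediate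
15 | 1-[4-(benzyloxy)-2-fluorophenyl]-2-[3-methoxy-5-(methoxymethoxy)phenyl]ethan-1-one | COCOc1cc(OC)cc(CC(=O)c2ccc(OCc3ccccc3)cc2F)c1 | intermediate
16 | sodium (Z)-3-[4-(benzyloxy)-2-fluorophenyl]-2-[3-methoxy-5-(methoxymethoxy)phenyl]-3-oxoprop-1-en-1-olate (not isolated) | [Na+].[O-]/C=C(/c1cc(OC)cc(OCOC)c1)C(=O)c1ccc(OCc2ccccc2)cc1F | intermediate
17 | 7-(benzyloxy)-3-[3-methoxy-5-(methoxymethoxy)phenyl]-4H-chromen-4-one | COCOc1cc(OC)cc(-c2coc3cc(OCc4ccccc4)ccc3c2=O)c1 | intermediate
18 | 7-(benzyloxy)-3-[3-methoxy-5-(methoxymethoxy)phenyl]chroman-4-one, C3 configurationally labile (not isolated) | COCOc1cc(OC)cc(C2COc3cc(OCc4ccccc4)ccc3C2=O)c1 | intermediate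
19 | (3R,4R)-7-(benzyloxy)-3-[3-methoxy-5-(methoxymethoxy)phenyl]chroman-4-ol, cis | COCOc1cc(OC)cc([C@@H]2COc3cc(OCc4ccccc4)ccc3[C@@H]2O)c1 | intermediate
20 | (3R)-3-[3-methoxy-5-(methoxymethoxy)phenyl]chroman-7-ol | COCOc1cc(OC)cc([C@@H]2COc3cc(O)ccc3C2)c1 | intermediate
21 | (3R)-3-[3-methoxy-5-(methoxymethoxy)phenyl]chroman-7-yl pivalate | COCOc1cc(OC)cc([C@@H]2COc3cc(OC(=O)C(C)(C)C)ccc3C2)c1 | intermediate
22 | (3R)-3-(3-hydroxy-5-methoxyphenyl)chroman-7-yl pivalate | COc1cc(O)cc([C@@H]2COc3cc(OC(=O)C(C)(C)C)ccc3C2)c1 | intermediate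
23 | (3R)-3-{3-methoxy-5-[(triisopropylsilyl)oxy]phenyl}chroman-7-yl pivalate | COc1cc(O[Si](C(C)C)(C(C)C)C(C)C)cc([C@@H]2COc3cc(OC(=O)C(C)(C)C)ccc3C2)c1 | intermediate
24 | (3R)-3-(2-hydroxy-4,5-dimethoxyphenyl)-2,3-dihydro-7H-chromen-7-one, para-quinone methide (not isolated) | COc1cc(O)c(cc1OC)[C@@H]1COC2=CC(=O)C=CC2=C1 | intermediate
25 | (3R)-3-{2-[(3R,4S)-7-hydroxy-3-(2-hydroxy-4,5-dimethoxyphenyl)chroman-4-yl]-3-methoxy-5-[(triisopropylsilyl)oxy]phenyl}chroman-7-yl pivalate | COc1cc(O)c([C@@H]2COc3cc(O)ccc3[C@H]2c2c(OC)cc(O[Si](C(C)C)(C(C)C)C(C)C)cc2[C@@H]2COc3cc(OC(=O)C(C)(C)C)ccc3C2)cc1OC | intermediate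
26 | (3R)-3-{5-hydroxy-2-[(3R,4S)-7-hydroxy-3-(2-hydroxy-4,5-dimethoxyphenyl)chroman-4-yl]-3-methoxyphenyl}chroman-7-yl pivalate (not isolated) | COc1cc(O)c([C@@H]2COc3cc(O)ccc3[C@H]2c2c(OC)cc(O)cc2[C@@H]2COc3cc(OC(=O)C(C)(C)C)ccc3C2)cc1OC | intermediate
27 | (3R,4S)-3-(2-hydroxy-4,5-dimethoxyphenyl)-4-{4-hydroxy-2-[(3R)-7-hydroxychroman-3-yl]-6-methoxyphenyl}chroman-7-ol | COc1cc(O)c([C@@H]2COc3cc(O)ccc3[C@H]2c2c(OC)cc(O)cc2[C@@H]2COc3cc(O)ccc3C2)cc1OC | target

**Summary**

Total steps: 17. Longest linear sequence: 10 steps (13 → 14 → 15 → 17 → 19 → 20 → 21 → 22 → 23 → 25 → 27; equally long from 4 through 12).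

Steps most likely to fail:

1. Step 16. The C4 cation may attack 23 at another ring carbon, or attack unreacted 11 or the product, since the wanted carbon is flanked by a methoxy group and the chromanyl group. Reversible loss of the C3 proton from the cation would also erode the configuration at C3. The fallback sets out from 22 and blocks the competing positions instead of shielding them. Amine-directed ortho-bromination of the free ring D phenol (NBS, 2 equiv, catalytic iPr2NH, CH2Cl2) should give (3R)-3-(2,4-dibromo-3-hydroxy-5-methoxyphenyl)chroman-7-yl pivalate F1, in which only the carbon para to the hydroxyl is left open on ring D. Union of F1 with 11 under the acid conditions of step 16 should then give the 3,5-dibromo analogue of 26, F2. Hydrodebromination (H2, Pd/C, Et3N, EtOAc–MeOH) comes back to the route at 26, which is saponified as in step 17.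

2. Step 5. Fluoride displacement by the delocalised enolate oxygen may stall, because the para-alkoxy group weakens the activating C4 carbonyl, and at the high temperature deformylation or intermolecular substitution may take over. The fallback sets out from 6 and closes the ring in the classical direction. SNAr with the alkoxide of 2-(methylsulfonyl)ethanol (NaH, DMF), followed by loss of methyl vinyl sulfone, should give 2-[4,5-dimethoxy-2-(methoxymethoxy)phenyl]-1-[2-hydroxy-4-(methoxymethoxy)phenyl]ethan-1-one F3. Condensation of F3 with N,N-dimethylformamide dimethyl acetal (toluene, 100 °C) then forms the enaminone and cyclises through the phenol oxygen, coming back to the route at 8.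

3. Step 6. The conjugate reduction of the isoflavone may be slow, the dynamic kinetic resolution may give incomplete enantio- or cis-selectivity, and the acid stage may cause elimination to the isoflav-3-ene. The fallback sets out from 8 and replaces catalyst control by separation of diastereomers. Conjugate reduction with Li[HB(s-Bu)3] (THF, −78 °C) gives the isoflavanone 9. NaBH4 in MeOH then gives racemic 3-[4,5-dimethoxy-2-(methoxymethoxy)phenyl]-7-(methoxymethoxy)chroman-4-ol F4. HCl in MeOH closes F4 to racemic cis-3-hydroxy-8,9-dimethoxypterocarpan F5. Coupling of F5 with enantiopure 23 as in step 16 gives 25 together with its (3S,4R)-diastereomer at unit 1, F6, which is removed by chromatography. The fallback comes back to the route at 25.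

**Further compounds**

F1 | step 16 | (3R)-3-(2,4-dibromo-3-hydroxy-5-methoxyphenyl)chroman-7-yl pivalate | COc1cc([C@@H]2COc3cc(OC(=O)C(C)(C)C)ccc3C2)c(Br)c(O)c1Br
F2 | step 16 | (3R)-3-{3,5-dibromo-4-hydroxy-2-[(3R,4S)-7-hydroxy-3-(2-hydroxy-4,5-dimethoxyphenyl)chroman-4-yl]-6-methoxy... ring D numbered from the chroman-4-yl carbon; the 3,5-dibromo analogue of 26 | COc1cc(O)c([C@@H]2COc3cc(O)ccc3[C@H]2c2c(OC)c(Br)c(O)c(Br)c2[C@@H]2COc3cc(OC(=O)C(C)(C)C)ccc3C2)cc1OC
F3 | step 5 | 2-[4,5-dimethoxy-2-(methoxymethoxy)phenyl]-1-[2-hydroxy-4-(methoxymethoxy)phenyl]ethan-1-one | COCOc1cc(OC)c(OC)cc1CC(=O)c1ccc(OCOC)cc1O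
F4 | step 6 | racemic 3-[4,5-dimethoxy-2-(methoxymethoxy)phenyl]-7-(methoxymethoxy)chroman-4-ol | COCOc1cc(OC)c(OC)cc1C1COc2cc(OCOC)ccc2C1O
F5 | step 6 | racemic cis-8,9-dimethoxy-6a,11a-dihydro-6H-[1]benzofuro[3,2-c]chromen-3-ol | COc1cc2c(cc1OC)C1COc3cc(O)ccc3C1O2
F6 | step 6 | (3R)-3-{2-[(3S,4R)-7-hydroxy-3-(2-hydroxy-4,5-dimethoxyphenyl)chroman-4-yl]-3-methoxy-5-[(triisopropylsilyl)oxy]phenyl}chroman-7-yl pivalate | COc1cc(O)c([C@H]2COc3cc(O)ccc3[C@@H]2c2c(OC)cc(O[Si](C(C)C)(C(C)C)C(C)C)cc2[C@@H]2COc3cc(OC(=O)C(C)(C)C)ccc3C2)cc1OC
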